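The target is cut at both lactone C–O bonds and at C3–C4 and C3'–C4'. This exposes a succinic acid whose α-carbons C3 and C3' each adjoin a benzylic carbon (C4, C4') carrying a polyoxygenated aryl ring and a 4-hydroxyphenyl ring. Drawing each 4-hydroxyphenyl ring as a 4-oxocyclohexene ketal turns both bonds into the σ bonds of ester-enolate [3,3] shifts. One double Ireland–Claisen rearrangement of a succinate diester of two (R)-configured (E)-2-arylidenecyclohexanols therefore forms both bonds and all four stereocentres. Ketal hydrolysis, dehydrogenation, demethylation and lactonization to the two chroman-2-one rings follow.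

Key step: step 11

Remark: locants 2–4 and 2'–4' are those of the two chroman-2-one rings (unprimed = 5,7-dihydroxy half, ring A; primed = 5,6,7,8-tetrahydroxy half, ring B); a ketene acetal is called Z when the succinate chain is cis to the silyloxy group.
Remark: a tetramethoxybenzene carries only four of the five oxygens of the ring B aryl group, so the fifth oxygen is installed in steps 2 and 3 before formylation.

Step 1
Reactants: 1 cyclohexane-1,3-dione
Product: 2 1,4-dioxaspiro[4.5]decan-7-one
Conditions: HOCH2CH2OH (1 equiv), TsOH·H2O (cat.), toluene, reflux, Dean–Stark; distillation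
Reagents that add atoms: ethylene glycol, OCCO
Why: Acid-catalysed dioxolane formation with azeotropic water removal converts the enolised dione, through its 2-hydroxyethyl enol ether and intramolecular conjugate addition of the hydroxyl, into the mono-ketal, and one equivalent of diol limits bis-ketal formation.

Step 2
Reactants: 3 1,2,3,4-tetramethoxybenzene
Product: 6 2,3,4,5-tetramethoxyphenol, via aryllithium 4 (not isolated), via lithium aryltrimethoxyborate 5 (not isolated)
Conditions: n-BuLi, TMEDA, THF, 0 °C; B(OMe)3, −78 °C → rt; 30% H2O2, 0 °C → rt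
Reagents that add atoms: hydrogen peroxide, OO
Why: Directed ortho-lithiation next to a methoxy group, borylation and oxidative aryl migration from boron to oxygen (boronate oxidation) place the missing fifth oxygen on one of the two equivalent free ring positions.

Step 3
Reactants: 6 2,3,4,5-tetramethoxyphenol
Product: 7 pentamethoxybenzene
Conditions: MeI, K2CO3, acetone, reflux
Reagents that add atoms: iodomethane, CI
Why: Williamson O-methylation of the phenoxide is unambiguous because the phenol oxygen is the only nucleophilic site.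

Step 4
Reactants: 7 pentamethoxybenzene
Product: 10 pentamethoxybenzaldehyde, via aryllithium 8 (not isolated), via lithium hemiaminal alkoxide 9 (not isolated)
Conditions: n-BuLi, THF, 0 °C; DMF, 0 °C → rt; H2O
Reagents that add atoms: N,N-dimethylformamide, CN(C)C=O
Why: The single ring hydrogen lies between two methoxy groups and is removed cleanly (directed ortho-metalation), and the aryllithium is formylated by DMF (Bouveault aldehyde synthesis).

Step 5
Reactants: 2 1,4-dioxaspiro[4.5]decan-7-one, 11 2,4,6-trimethoxybenzaldehyde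
Product: 15 (E)-8-(2,4,6-trimethoxybenzylidene)-1,4-dioxaspiro[4.5]decan-7-one, via lithium enolate 12 (not isolated), via lithium aldolate 13 (not isolated), via mesylate 14 (not isolated)
Conditions: LiN(iPr)2, THF, −78 °C; 11; MsCl, −78 → 0 °C; DBU, 0 °C → rt
Reagents that add atoms: none
Why: Kinetic deprotonation at −78 °C takes the unhindered C8 methylene remote from the ketal, a directed aldol addition to the non-enolisable aldehyde follows, and base elimination of the in-flask mesylate (E1cB) should give the enone with the aryl group trans to the carbonyl, the sterically favoured E isomer.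

Step 6
Reactants: 2 1,4-dioxaspiro[4.5]decan-7-one, 10 pentamethoxybenzaldehyde
Product: 19 (E)-8-(pentamethoxybenzylidene)-1,4-dioxaspiro[4.5]decan-7-one, via sodium enolate 16 (not isolated), via sodium aldolate 17 (not isolated), via mesylate 18 (not isolated)
Conditions: NaN(SiMe3)2 (0.98 equiv), THF, −78 °C; 10; MsCl, −78 → 0 °C; DBU, 0 °C → rt
Reagents that add atoms: none
Why: For this aldehyde, whose ortho-methoxy groups are buttressed by the meta ones, the more reactive sodium enolate is used: NaN(SiMe3)2 at −78 °C again removes a proton from the unhindered C8 methylene, a directed aldol addition follows, and E1cB elimination of the in-flask mesylate should give the E enone with the aryl group away from the carbonyl.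

Step 7
Reactants: 15 (E)-8-(2,4,6-trimethoxybenzylidene)-1,4-dioxaspiro[4.5]decan-7-one
Product: 20 (7R,8E)-8-(2,4,6-trimethoxybenzylidene)-1,4-dioxaspiro[4.5]decan-7-ol
Conditions: (S)-1-methyl-3,3-diphenyltetrahydro-1H,3H-pyrrolo[1,2-c][1,3,2]oxazaborole (0.2 equiv), catecholborane, toluene, −78 °C; MeOH, then aq. NaOH wash
Reagents that add atoms: none
Why: In this Corey–Bakshi–Shibata reduction the fully substituted arylidene-bearing carbon acts as the large group and the ring CH2 as the small one, so the (S)-oxazaborolidine should deliver hydride to the face that gives the (R)-carbinol, while catecholborane at −78 °C leaves alkene and ketal untouched.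

Step 8
Reactants: 19 (E)-8-(pentamethoxybenzylidene)-1,4-dioxaspiro[4.5]decan-7-one
Product: 21 (7R,8E)-8-(pentamethoxybenzylidene)-1,4-dioxaspiro[4.5]decan-7-ol
Conditions: (S)-1-methyl-3,3-diphenyltetrahydro-1H,3H-pyrrolo[1,2-c][1,3,2]oxazaborole (0.2 equiv), catecholborane, toluene, −78 °C; MeOH, then aq. NaOH wash
Reagents that add atoms: none
Why: The Corey–Bakshi–Shibata reduction follows the same model as in step 7, with the arylidene side as the large group, and should set the (R)-carbinol by catalyst control.

Step 9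
Reactants: 20 (7R,8E)-8-(2,4,6-trimethoxybenzylidene)-1,4-dioxaspiro[4.5]decan-7-ol, 22 succinic anhydride
Product: 23 hemisuccinate 4-oxo-4-{[(7R,8E)-8-(2,4,6-trimethoxybenzylidene)-1,4-dioxaspiro[4.5]decan-7-yl]oxy}butanoic acid
Conditions: Et3N, 4-(dimethylamino)pyridine (cat.), CH2Cl2, rt; pH 5 phosphate buffer work-up
Reagents that add atoms: none
Why: Acyl-transfer-catalysed ring opening of the cyclic anhydride by the secondary alcohol stops at the half-ester, and the basic medium protects the ionisable allylic C–O bond and the ketal.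

Step 10
Reactants: 23 hemisuccinate of 20, 21 (7R,8E)-8-(pentamethoxybenzylidene)-1,4-dioxaspiro[4.5]decan-7-ol
Product: 24 mixed succinate diester 1-[(7R,8E)-8-(pentamethoxybenzylidene)-1,4-dioxaspiro[4.5]decan-7-yl] 4-[(7R,8E)-8-(2,4,6-trimethoxybenzylidene)-1,4-dioxaspiro[4.5]decan-7-yl] butanedioate
Conditions: EDC·HCl, 4-(dimethylamino)pyridine, CH2Cl2, 0 °C → rt; chromatography on Et3N-buffered silica
Reagents that add atoms: none
Why: Steglich esterification joins the acid and the second allylic alcohol under neutral conditions, so neither carbinol centre nor alkene geometry is disturbed.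

Step 11
Reactants: 24 mixed succinate diester
Product: 29 (2S,3S)-2-[(R)-(1,4-dioxaspiro[4.5]dec-7-en-8-yl)(2,4,6-trimethoxyphenyl)methyl]-3-[(R)-(1,4-dioxaspiro[4.5]dec-7-en-8-yl)(pentamethoxyphenyl)methyl]succinic acid, via dilithium bis-enolate 25 (not isolated), via bis(silyl ketene acetal) 26 (not isolated), via half-rearranged ketene acetal 27 (not isolated), via bis(silyl ester) 28 (not isolated)
Conditions: LiN(iPr)2 (2.6 equiv), THF–DMPU (3:1), −78 °C; TMSCl–Et3N (1:1), −78 °C → rt, then 60 °C; aq. NaH2PO4 work-up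
Reagents that add atoms: none
Why: Double deprotonation of the succinate and O-silylation give the bis(silyl ketene acetal) 26, and on warming each allyl vinyl ether unit undergoes a concerted, suprafacial [3,3]-sigmatropic shift, first to 27 and then to the bis(silyl ester) 28, which water cleaves to 29. The closest known reaction is the Ireland–Claisen ester-enolate rearrangement in its double version on bis-allylic succinates; no ring is closed. C4 and C4' are controlled by the carbinol centres through 1,3-chirality transfer: in the chair transition state the ring CH2 on the carbinol carbon is pseudo-equatorial and the new bond forms at the arylidene carbon on the face from which the C–O bond departs, so an (R)-carbinol with an E-alkene gives an (R)-benzylic centre. C3 and C3' are controlled by the ketene acetal geometry: with the succinate chain cis to OSiMe3 it lies pseudo-equatorial in the same chair and gives the (S) centres, so that each half emerges as the 3S,4R pair. The step needs chair over boat and one ketene acetal geometry at both termini; the first is the normal preference of an exocyclic E-allyl unit whose large groups can all be pseudo-equatorial, and the second is secured by enolization in the presence of DMPU, which gives the enolate with the chain cis to the O–Li bond. The two carbinol centres are reagent-set with the same sense, so both rearrangements are matched and the pseudo-C2-symmetric 2,3-disubstituted succinate results.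

Step 12
Reactants: 29 bis-ketal succinic acid
Product: 30 dimethyl (2S,3S)-2-[(R)-(1,4-dioxaspiro[4.5]dec-7-en-8-yl)(2,4,6-trimethoxyphenyl)methyl]-3-[(R)-(1,4-dioxaspiro[4.5]dec-7-en-8-yl)(pentamethoxyphenyl)methyl]succinate
Conditions: TMSCHN2, toluene–MeOH (4:1), 0 °C → rt
Reagents that add atoms: trimethylsilyldiazomethane, C[Si](C)(C)C=[N+]=[N-]
Why: Diazoalkane O-methylation of the carboxylic acids is neutral, so ketals and α-stereocentres are untouched, and it masks the γ,δ-unsaturated acids, which could otherwise add to the ring alkenes under the acid and palladium conditions that follow.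

Step 13
Reactants: 30 bis-ketal dimethyl ester
Product: 31 dimethyl (2S,3S)-2-[(R)-(4-oxocyclohex-1-en-1-yl)(2,4,6-trimethoxyphenyl)methyl]-3-[(R)-(4-oxocyclohex-1-en-1-yl)(pentamethoxyphenyl)methyl]succinate
Conditions: pyridinium p-toluenesulfonate (cat.), acetone–H2O (10:1), 50 °C
Reagents that add atoms: water, O
Why: Mild acid-catalysed hydrolysis of the dioxolanes releases both ketones without protonating the trisubstituted alkenes, and any shift of a β,γ-alkene into conjugation is harmless because all such isomers converge in step 14.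

Step 14
Reactants: 31 bis(cyclohexenone) dimethyl ester
Product: 32 dimethyl (2S,3S)-2-[(R)-(4-hydroxyphenyl)(2,4,6-trimethoxyphenyl)methyl]-3-[(R)-(4-hydroxyphenyl)(pentamethoxyphenyl)methyl]succinate
Conditions: Pd(OCOCF3)2 (10 mol %), 2-(dimethylamino)pyridine (20 mol %), TsOH·H2O (40 mol %), DMSO, O2 (1 atm), 80 °C
Reagents that add atoms: none
Why: In this palladium-catalysed aerobic dehydrogenation of cyclohexenones to phenols, a divalent palladium enolate undergoes β-hydride elimination to a cyclohexadienone that tautomerises to the 4-substituted phenol, and the benzylic centres C4 and C4' are neither enolisable nor part of the ring being oxidised.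

Step 15
Reactants: 32 bis(4-hydroxyphenyl) dimethyl ester
Product: 34 (3S,4R)-5,7-dihydroxy-4-(4-hydroxyphenyl)-3-[(3S,4R)-5,6,7,8-tetrahydroxy-4-(4-hydroxyphenyl)-2-oxochroman-3-yl]chroman-2-one, via decaphenol diester 33 (not isolated)
Conditions: BBr3 (excess), CH2Cl2, −78 °C → rt; H2O, then 1 M HCl–THF, 40 °C, under argon with degassed solvents
Reagents that add atoms: none
Why: Boron tribromide cleaves all eight aryl methyl ethers (Lewis-acid ether dealkylation), and the acid formed on quench drives lactonization of each methyl ester with an ortho-hydroxyl of the aryl ring on the neighbouring benzylic carbon to the six-membered dihydrocoumarin, the 2,6-dioxygenation of both aryl rings making the two ortho-hydroxyls equivalent and the acidic medium leaving C3 and C3' unepimerised.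

Compound list
1 | cyclohexane-1,3-dione | O=C1CCCC(=O)C1 | starting material
2 | 1,4-dioxaspiro[4.5]decan-7-one | O=C1CCCC2(C1)OCCO2 | intermediate
3 | 1,2,3,4-tetramethoxybenzene | COc1ccc(OC)c(OC)c1OC | starting material
4 | (2,3,4,5-tetramethoxyphenyl)lithium | [Li]c1cc(OC)c(OC)c(OC)c1OC | intermediate
5 | lithium trimethoxy(2,3,4,5-tetramethoxyphenyl)borate | [Li+].CO[B-](OC)(OC)c1cc(OC)c(OC)c(OC)c1OC | intermediate
6 | 2,3,4,5-tetramethoxyphenol | COc1cc(O)c(OC)c(OC)c1OC | intermediate
7 | pentamethoxybenzene | COc1cc(OC)c(OC)c(OC)c1OC | intermediate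
8 | (pentamethoxyphenyl)lithium | [Li]c1c(OC)c(OC)c(OC)c(OC)c1OC | intermediate
9 | lithium (dimethylamino)(pentamethoxyphenyl)methanolate | [Li+].[O-]C(N(C)C)c1c(OC)c(OC)c(OC)c(OC)c1OC | intermediate
10 | pentamethoxybenzaldehyde | O=Cc1c(OC)c(OC)c(OC)c(OC)c1OC | intermediate
11 | 2,4,6-trimethoxybenzaldehyde | COc1cc(OC)c(C=O)c(OC)c1 | starting material
12 | lithium 1,4-dioxaspiro[4.5]dec-7-en-7-olate (kinetic lithium enolate of 2) | [Li+].[O-]C1=CCCC2(C1)OCCO2 | intermediate
13 | lithium (7-oxo-1,4-dioxaspiro[4.5]decan-8-yl)(2,4,6-trimethoxyphenyl)methanolate, diastereomer mixture | [Li+].[O-]C(c1c(OC)cc(OC)cc1OC)C1CCC2(CC1=O)OCCO2 | intermediate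
14 | (7-oxo-1,4-dioxaspiro[4.5]decan-8-yl)(2,4,6-trimethoxyphenyl)methyl methanesulfonate, diastereomer mixture | CS(=O)(=O)OC(c1c(OC)cc(OC)cc1OC)C1CCC2(CC1=O)OCCO2 | intermediate
15 | (E)-8-(2,4,6-trimethoxybenzylidene)-1,4-dioxaspiro[4.5]decan-7-one | O=C1CC2(OCCO2)CC/C1=C\c1c(OC)cc(OC)cc1OC | intermediate
16 | sodium 1,4-dioxaspiro[4.5]dec-7-en-7-olate (kinetic sodium enolate of 2) | [Na+].[O-]C1=CCCC2(C1)OCCO2 | intermediate
17 | sodium (7-oxo-1,4-dioxaspiro[4.5]decan-8-yl)(pentamethoxyphenyl)methanolate, diastereomer mixture | [Na+].[O-]C(c1c(OC)c(OC)c(OC)c(OC)c1OC)C1CCC2(CC1=O)OCCO2 | intermediate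
18 | (7-oxo-1,4-dioxaspiro[4.5]decan-8-yl)(pentamethoxyphenyl)methyl methanesulfonate, diastereomer mixture | CS(=O)(=O)OC(c1c(OC)c(OC)c(OC)c(OC)c1OC)C1CCC2(CC1=O)OCCO2 | intermediate
19 | (E)-8-(pentamethoxybenzylidene)-1,4-dioxaspiro[4.5]decan-7-one | O=C1CC2(OCCO2)CC/C1=C\c1c(OC)c(OC)c(OC)c(OC)c1OC | intermediate
20 | (7R,8E)-8-(2,4,6-trimethoxybenzylidene)-1,4-dioxaspiro[4.5]decan-7-ol | O[C@@H]1CC2(OCCO2)CC/C1=C\c1c(OC)cc(OC)cc1OC | intermediate
21 | (7R,8E)-8-(pentamethoxybenzylidene)-1,4-dioxaspiro[4.5]decan-7-ol | O[C@@H]1CC2(OCCO2)CC/C1=C\c1c(OC)c(OC)c(OC)c(OC)c1OC | intermediate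
22 | succinic anhydride | O=C1CCC(=O)O1 | starting material
23 | hemisuccinate of 20 | OC(=O)CCC(=O)O[C@@H]1CC2(OCCO2)CC/C1=C\c1c(OC)cc(OC)cc1OC | intermediate
24 | mixed succinate diester of 20 and 21 | O=C(CCC(=O)O[C@@H]1CC2(OCCO2)CC/C1=C\c1c(OC)c(OC)c(OC)c(OC)c1OC)O[C@@H]1CC2(OCCO2)CC/C1=C\c1c(OC)cc(OC)cc1OC | intermediate
25 | dilithium bis-enolate of 24, both chain carbons cis to O–Li | [Li+].[Li+].[O-]/C(O[C@@H]1CC2(OCCO2)CC/C1=C\c1c(OC)cc(OC)cc1OC)=C\C=C(/[O-])O[C@@H]1CC2(OCCO2)CC/C1=C\c1c(OC)c(OC)c(OC)c(OC)c1OC | intermediate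
26 | (1Z,3Z)-bis(trimethylsilyl ketene acetal) of 24 | C[Si](C)(C)O/C(O[C@@H]1CC2(OCCO2)CC/C1=C\c1c(OC)cc(OC)cc1OC)=C\C=C(/O[Si](C)(C)C)O[C@@H]1CC2(OCCO2)CC/C1=C\c1c(OC)c(OC)c(OC)c(OC)c1OC | intermediate
27 | half-rearranged trimethylsilyl ester Z-ketene acetal, drawn with the trimethoxyphenyl terminus rearranged first (the other order is equally possible) | C[Si](C)(C)OC(=O)[C@@H]([C@H](C1=CCC2(OCCO2)CC1)c1c(OC)cc(OC)cc1OC)/C=C(\O[Si](C)(C)C)O[C@@H]1CC2(OCCO2)CC/C1=C\c1c(OC)c(OC)c(OC)c(OC)c1OC | intermediate
28 | bis(trimethylsilyl) ester of 29 | C[Si](C)(C)OC(=O)[C@@H]([C@H](C1=CCC2(OCCO2)CC1)c1c(OC)cc(OC)cc1OC)[C@@H](C(=O)O[Si](C)(C)C)[C@H](C1=CCC2(OCCO2)CC1)c1c(OC)c(OC)c(OC)c(OC)c1OC | intermediate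
29 | (2S,3S)-2-[(R)-(1,4-dioxaspiro[4.5]dec-7-en-8-yl)(2,4,6-trimethoxyphenyl)methyl]-3-[(R)-(1,4-dioxaspiro[4.5]dec-7-en-8-yl)(pentamethoxyphenyl)methyl]succinic acid | OC(=O)[C@@H]([C@H](C1=CCC2(OCCO2)CC1)c1c(OC)cc(OC)cc1OC)[C@@H](C(=O)O)[C@H](C1=CCC2(OCCO2)CC1)c1c(OC)c(OC)c(OC)c(OC)c1OC | intermediate
30 | dimethyl ester of 29 | COC(=O)[C@@H]([C@H](C1=CCC2(OCCO2)CC1)c1c(OC)cc(OC)cc1OC)[C@@H](C(=O)OC)[C@H](C1=CCC2(OCCO2)CC1)c1c(OC)c(OC)c(OC)c(OC)c1OC | intermediate
31 | dimethyl (2S,3S)-2-[(R)-(4-oxocyclohex-1-en-1-yl)(2,4,6-trimethoxyphenyl)methyl]-3-[(R)-(4-oxocyclohex-1-en-1-yl)(pentamethoxyphenyl)methyl]succinate | COC(=O)[C@@H]([C@H](C1=CCC(=O)CC1)c1c(OC)cc(OC)cc1OC)[C@@H](C(=O)OC)[C@H](C1=CCC(=O)CC1)c1c(OC)c(OC)c(OC)c(OC)c1OC | intermediate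
32 | dimethyl (2S,3S)-2-[(R)-(4-hydroxyphenyl)(2,4,6-trimethoxyphenyl)methyl]-3-[(R)-(4-hydroxyphenyl)(pentamethoxyphenyl)methyl]succinate | COC(=O)[C@@H]([C@H](c1ccc(O)cc1)c1c(OC)cc(OC)cc1OC)[C@@H](C(=O)OC)[C@H](c1ccc(O)cc1)c1c(OC)c(OC)c(OC)c(OC)c1OC | intermediate
33 | dimethyl (2S,3S)-2-[(R)-(4-hydroxyphenyl)(2,4,6-trihydroxyphenyl)methyl]-3-[(R)-(4-hydroxyphenyl)(pentahydroxyphenyl)methyl]succinate | COC(=O)[C@@H]([C@H](c1ccc(O)cc1)c1c(O)cc(O)cc1O)[C@@H](C(=O)OC)[C@H](c1ccc(O)cc1)c1c(O)c(O)c(O)c(O)c1O | intermediate
34 | (3S,4R)-5,7-dihydroxy-4-(4-hydroxyphenyl)-3-[(3S,4R)-5,6,7,8-tetrahydroxy-4-(4-hydroxyphenyl)-2-oxochroman-3-yl]chroman-2-one | O=C1Oc2cc(O)cc(O)c2[C@@H](c2ccc(O)cc2)[C@H]1[C@H]1C(=O)Oc2c(O)c(O)c(O)c(O)c2[C@H]1c1ccc(O)cc1 | target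

Total step count: 15.
Longest linear sequence: 11 steps (steps 2, 3, 4, 6, 8, 10, 11, 12, 13, 14, 15, from 3 to 34).

Steps most likely to fail

Step 11. The ketene acetal geometry may not be uniform at the two termini, which would erode control at C3 and C3'. The second shift at the crowded arylidene carbon may also be slow, so that silyl ketene acetal decomposition competes. The fallback forms the two bonds one at a time and sets out from hemisuccinate 23. Its carboxylate–enolate dianion (LiN(iPr)2, 2.2 equiv, THF–DMPU, −78 °C; TMSCl; warming) should undergo a single Ireland–Claisen rearrangement to (2R)-2-[(R)-(1,4-dioxaspiro[4.5]dec-7-en-8-yl)(2,4,6-trimethoxyphenyl)methyl]succinic acid F1. Dehydration with Ac2O gives its cyclic anhydride F2. Alcohol 21 with 4-(dimethylamino)pyridine opens F2 at the less hindered carbonyl next to the CH2 group to give the acid ester F3. A second single Ireland–Claisen rearrangement of F3 under the same conditions comes back to the route at diacid 29. Each rearrangement can then be tuned, and its diastereomers removed, on its own.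

Step 14. The electron-rich trimethoxyphenyl C–H bonds may be palladated, or the reaction may stall after only one of the two hindered rings has been aromatised. The fallback replaces the palladium enolate pathway by a sulfur-based enolate dehydrogenation and sets out from 31. DBU (cat.) moves both alkenes into conjugation to give the bis(4-oxocyclohex-2-en-1-yl) diester F4 (mixture of ring epimers). Kinetic deprotonation at the ketone α' positions with LiN(iPr)2 at −78 °C, which are more acidic and far less hindered than the tertiary ester α-CH groups, and treatment with N-tert-butylbenzenesulfinimidoyl chloride should give the cross-conjugated dienones. These tautomerise to the phenols on work-up, coming back to the route at 32.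

Step 15. Ether cleavage may be incomplete at the crowded pentamethoxyphenyl ring, and the tetrahydroxylated ring B may be air-oxidised during isolation, giving a polyphenol mixture that cannot be purified. The fallback changes the isolation to a derivatise–purify–release sequence and sets out from 32. After the BBr3 treatment and acid lactonization, the crude product is peracetylated (Ac2O, pyridine) to the octaacetate of the bis-lactone F5, which is stable to air and can be chromatographed free of partly methylated material. Acid hydrolysis of the aryl acetates (3 M HCl–THF, 50 °C, degassed, argon) then comes back to the route at target 34, the six-membered lactones being the stable form under acid.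

Further compounds
F1 | step 11 | (2R)-2-[(R)-(1,4-dioxaspiro[4.5]dec-7-en-8-yl)(2,4,6-trimethoxyphenyl)methyl]succinic acid | OC(=O)C[C@@H](C(=O)O)[C@H](C1=CCC2(OCCO2)CC1)c1c(OC)cc(OC)cc1OC
F2 | step 11 | cyclic anhydride of F1 (3-substituted dihydrofuran-2,5-dione) | O=C1C[C@H]([C@H](C2=CCC3(OCCO3)CC2)c2c(OC)cc(OC)cc2OC)C(=O)O1
F3 | step 11 | 4-[(7R,8E)-8-(pentamethoxybenzylidene)-1,4-dioxaspiro[4.5]decan-7-yl] hydrogen (2R)-2-[(R)-(1,4-dioxaspiro[4.5]dec-7-en-8-yl)(2,4,6-trimethoxyphenyl)methyl]succinate | OC(=O)[C@@H]([C@H](C1=CCC2(OCCO2)CC1)c1c(OC)cc(OC)cc1OC)CC(=O)O[C@@H]1CC2(OCCO2)CC/C1=C\c1c(OC)c(OC)c(OC)c(OC)c1OC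
F4 | step 14 | dimethyl (2S,3S)-2-[(S)-(4-oxocyclohex-2-en-1-yl)(2,4,6-trimethoxyphenyl)methyl]-3-[(S)-(4-oxocyclohex-2-en-1-yl)(pentamethoxyphenyl)methyl]succinate, mixture of epimers at the two ring C1 atoms (same spatial arrangement at the benzylic carbons as in 31, the descriptor changing only through the priority order) | COC(=O)[C@@H]([C@H](C1C=CC(=O)CC1)c1c(OC)cc(OC)cc1OC)[C@@H](C(=O)OC)[C@H](C1C=CC(=O)CC1)c1c(OC)c(OC)c(OC)c(OC)c1OC
F5 | step 15 | octaacetate of target 34 | O=C1Oc2cc(OC(C)=O)cc(OC(C)=O)c2[C@@H](c2ccc(OC(C)=O)cc2)[C@H]1[C@H]1C(=O)Oc2c(OC(C)=O)c(OC(C)=O)c(OC(C)=O)c(OC(C)=O)c2[C@H]1c1ccc(OC(C)=O)cc1
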